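**Plan**

- Retrosynthesis: the ester C–O bond is cut first (Mitsunobu). Then one [5+2] disconnection cuts the C4–C5 bond of the seven-membered ring and the C3a–C8a ring-fusion bond (azulene numbering), opening both rings to a monocyclic allene–vinylcyclopropane. Behind it lie the allene C–C bond (SN2'), the exocyclic methylene, the ketone C–C bond and the cyclopropane.
- Enabling feature: C5–C6=C7–C8–C8a of the seven-membered ring is the five-carbon unit of a ring-opened vinylcyclopropane. C4–C3a=C3 is what a 1,1-disubstituted allene leaves after its terminal C=C has reacted, and the five-membered ring is the tether between the two. The cyclopropane is a temporary ring and MOM a temporary protecting group.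
- Forward order: cyclopropane first (cis-fused lactone from isoprenol), then the 2-(alkoxymethyl)vinyl arm and the allene arm, then the five- and seven-membered rings together in step 9, then deprotection and esterification.
- Stereochemistry: the only stereocentre (C8a) is the quaternary cyclopropane carbon set by the enantioselective intramolecular cyclopropanation (step 3). The cis lactone fusion fixes the cis relation of the two arms, and the key step transfers the centre with retention.

Key step: step 9

Sense of induction: the alkene face that leads to the (1S,6S)-lactone 4 is chosen by the enantiomer of Rh2(MEPY)4 used.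

**Route**

Step 1
Reactants: 1 3-methylbut-3-en-1-ol
Product: 2 3-methylbut-3-en-1-yl 2-bromoacetate
Conditions: BrCH2COBr, NaHCO3, MeCN, 0 °C
Reagents that add atoms: bromoacetyl bromide, BrCC(Br)=O
Why: O-acylation of a primary alcohol by an acyl bromide under buffered conditions is fast at 0 °C and leaves the alkyl bromide and the alkene untouched.

Step 2
Reactants: 2 3-methylbut-3-en-1-yl 2-bromoacetate
Product: 3 3-methylbut-3-en-1-yl 2-diazoacetate
Conditions: TsNHNHTs, DBU, THF, 0 °C
Reagents that add atoms: N,N'-ditosylhydrazine, Cc1ccc(cc1)S(=O)(=O)NNS(=O)(=O)c1ccc(C)cc1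
Why: Diazoacetate synthesis from a bromoacetate: the hydrazide anion displaces bromide and DBU then expels two sulfinates, conditions mild enough for the alkene.

Step 3
Reactants: 3 3-methylbut-3-en-1-yl 2-diazoacetate
Product: 4 (1S,6S)-6-methyl-3-oxabicyclo[4.1.0]heptan-2-one
Conditions: Rh2(MEPY)4 (dirhodium tetrakis[methyl 2-oxopyrrolidine-5-carboxylate], 1 mol %; the antipode that furnishes the (1S,6S)-lactone), CH2Cl2, reflux, slow addition of 3
Reagents that add atoms: none
Why: Enantioselective intramolecular cyclopropanation of a homoallylic diazoacetate by a chiral carboxamidate carbene of divalent rhodium; the tether allows only the cis-fused lactone, so both stereocentres arise together, and the ligand pocket selects the alkene face.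

Step 4
Reactants: 4 (1S,6S)-6-methyl-3-oxabicyclo[4.1.0]heptan-2-one
Product: 6 1-[(1S,2S)-2-(2-hydroxyethyl)-2-methylcyclopropyl]-2-(methoxymethoxy)ethan-1-one, via lithium hemiketal alkoxide 5 (not isolated)
Conditions: Bu3SnCH2OMOM, n-BuLi, THF, −78 °C; then 4, −78 °C; H2O quench
Reagents that add atoms: tributyl[(methoxymethoxy)methyl]stannane, CCCC[Sn](CCCC)(CCCC)COCOC
Why: Addition of an α-alkoxymethyllithium (made by tin–lithium exchange) to a lactone stops at the lithium hemiketal alkoxide at −78 °C, so one CH2OMOM group is delivered and neither stereocentre is touched.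

Step 5
Reactants: 6 1-[(1S,2S)-2-(2-hydroxyethyl)-2-methylcyclopropyl]-2-(methoxymethoxy)ethan-1-one
Product: 7 2-{(1S,2S)-2-[3-(methoxymethoxy)prop-1-en-2-yl]-1-methylcyclopropyl}ethan-1-ol
Conditions: Ph3PCH3Br, KOtBu (3 equiv each), THF, 0 °C to rt
Reagents that add atoms: methyltriphenylphosphonium bromide, C[P+](c1ccccc1)(c1ccccc1)c1ccccc1.[Br-]
Why: Wittig methylenation; the excess ylide keeps the substrate as the open keto alkoxide (any ring–chain tautomer of 6 reverts to it under base), and the cyclopropyl α-CH is too weakly acidic to epimerise.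

Step 6
Reactants: 7 2-{(1S,2S)-2-[3-(methoxymethoxy)prop-1-en-2-yl]-1-methylcyclopropyl}ethan-1-ol
Product: 8 (1S,2S)-1-(2-bromoethyl)-2-[3-(methoxymethoxy)prop-1-en-2-yl]-1-methylcyclopropane
Conditions: CBr4, PPh3, 2,6-lutidine, CH2Cl2, 0 °C
Reagents that add atoms: carbon tetrabromide, BrC(Br)(Br)Br
Why: Appel bromination of a primary alcohol (SN2 on the alkoxyphosphonium ion) is, with the amine buffer, mild enough for the MOM acetal and the vinylcyclopropane.

Step 7
Reactants: 9 4-methylpent-2-yn-1-ol
Product: 10 4-methylpent-2-yn-1-yl methanesulfonate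
Conditions: MsCl, Et3N, CH2Cl2, 0 °C
Reagents that add atoms: methanesulfonyl chloride, CS(=O)(=O)Cl
Why: Sulfonylation of a primary propargylic alcohol is a routine mesylation, and the product is used directly.

Step 8
Reactants: 8 (1S,2S)-1-(2-bromoethyl)-2-[3-(methoxymethoxy)prop-1-en-2-yl]-1-methylcyclopropane; 10 4-methylpent-2-yn-1-yl methanesulfonate
Product: 12 (1R,2S)-2-[3-(methoxymethoxy)prop-1-en-2-yl]-1-methyl-1-[3-(propan-2-yl)penta-3,4-dien-1-yl]cyclopropane, via Grignard reagent 11 (not isolated)
Conditions: Mg turnings, THF, 40 °C; then 10, CuBr·SMe2 (10 mol %), THF, −78 to −20 °C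
Reagents that add atoms: none
Why: Copper-catalysed anti-SN2' substitution of a propargylic sulfonate by a Grignard reagent: the alkylcopper attacks the alkyne carbon bearing the isopropyl group as the mesylate leaves, giving the 1,1-disubstituted terminal allene, and the carbanion is two carbons from the ring so the cyclopropane stays closed.

Step 9
Reactants: 12 (1R,2S)-2-[3-(methoxymethoxy)prop-1-en-2-yl]-1-methyl-1-[3-(propan-2-yl)penta-3,4-dien-1-yl]cyclopropane
Product: 13 (8aR)-6-[(methoxymethoxy)methyl]-8a-methyl-3-(propan-2-yl)-1,2,4,5,8,8a-hexahydroazulene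
Conditions: [Rh(CO)2Cl]2 (5 mol %), degassed toluene (0.01 M), 90 °C
Reagents that add atoms: none
Why: Proposed new method: monovalent rhodium, bound to the vinyl group and to the allene held cis to it, should insert into the cyclopropane bond between the alkenyl-bearing CH and the quaternary carbon to give a σ-alkyl π-allyl rhodacycle of trivalent rhodium, the terminal C=CH2 π bond of the allene then inserts into the Rh–C(quaternary) bond with C–C bond formation at the central allene carbon, and reductive elimination between the two CH2 termini of the resulting bis-allyl complex releases the product. The closest known reaction types are the rhodium-catalysed intramolecular [5+2] cycloaddition of vinylcyclopropanes with tethered allenes and the [5+2] mode of vinylcyclopropanes that carry a cis alkene tether on the cyclopropane; new here are the tether on a fully substituted cyclopropane carbon and the use of the distal allene π bond. The five-membered ring closes by 5-exo attack on the central allene carbon through the π bond lying in the plane of the tether, which leaves the other allene π bond as the endocyclic tetrasubstituted C3=C3a alkene, and the seven-membered ring closes by allyl–allyl reductive elimination (C4–C5), a formal insertion of two allene carbons into the three-membered ring. No stereocentre is created: C8a is the quaternary cyclopropane carbon, and oxidative addition and migratory insertion both proceed with retention at it. The step needs cleavage of the more substituted cyclopropane bond (only this bond puts rhodium within reach of the chelating allene), seven- over five-membered reductive elimination (the cis arrangement of the two arms gives the anti allyl geometry that can hold a cis ring alkene) and reaction of the distal allene π bond at its CH2 end (the proximal bond would need a four-membered ring, and coupling at the isopropyl-bearing terminus would give a bridged ring with a second quaternary carbon).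

Step 10
Reactants: 13 (8aR)-6-[(methoxymethoxy)methyl]-8a-methyl-3-(propan-2-yl)-1,2,4,5,8,8a-hexahydroazulene
Product: 14 [(8aR)-8a-methyl-3-(propan-2-yl)-1,2,4,5,8,8a-hexahydroazulen-6-yl]methanol
Conditions: TMSOTf, 2,2'-bipyridyl, CH2Cl2, 0 °C; then H2O
Reagents that add atoms: none
Why: MOM cleavage through the 2,2'-bipyridinium intermediate formed with TMSOTf and hydrolysed by water runs under buffered, nearly neutral conditions, so neither alkene should migrate.

Step 11
Reactants: 14 [(8aR)-8a-methyl-3-(propan-2-yl)-1,2,4,5,8,8a-hexahydroazulen-6-yl]methanol; 15 4-hydroxy-3-methoxybenzoic acid (vanillic acid)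
Product: 16 [(8aR)-8a-methyl-3-(propan-2-yl)-1,2,4,5,8,8a-hexahydroazulen-6-yl]methyl 4-hydroxy-3-methoxybenzoate
Conditions: PPh3, DIAD, THF, 0 °C to rt
Reagents that add atoms: none
Why: Mitsunobu esterification: the carboxylic acid, far more acidic than the phenol, is the pronucleophile that is activated, so the phenol needs no protection, and the primary allylic alkoxyphosphonium ion is displaced in an SN2 sense without allylic transposition.

**Compound list**

1 | 3-methylbut-3-en-1-ol | C=C(C)CCO | starting material
2 | 3-methylbut-3-en-1-yl 2-bromoacetate | C=C(C)CCOC(=O)CBr | intermediate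
3 | 3-methylbut-3-en-1-yl 2-diazoacetate | C=C(C)CCOC(=O)C=[N+]=[N-] | intermediate
4 | (1S,6S)-6-methyl-3-oxabicyclo[4.1.0]heptan-2-one (cis-fused cyclopropane lactone) | O=C1OCC[C@]2(C)C[C@H]12 | intermediate
5 | lithium (1S,6S)-2-[(methoxymethoxy)methyl]-6-methyl-3-oxabicyclo[4.1.0]heptan-2-olate (both C2 epimers) | COCOCC1(O[Li])OCC[C@]2(C)C[C@H]12 | intermediate
6 | 1-[(1S,2S)-2-(2-hydroxyethyl)-2-methylcyclopropyl]-2-(methoxymethoxy)ethan-1-one | COCOCC(=O)[C@H]1C[C@@]1(C)CCO | intermediate
7 | 2-{(1S,2S)-2-[3-(methoxymethoxy)prop-1-en-2-yl]-1-methylcyclopropyl}ethan-1-ol | C=C(COCOC)[C@H]1C[C@@]1(C)CCO | intermediate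
8 | (1S,2S)-1-(2-bromoethyl)-2-[3-(methoxymethoxy)prop-1-en-2-yl]-1-methylcyclopropane | C=C(COCOC)[C@H]1C[C@@]1(C)CCBr | intermediate
9 | 4-methylpent-2-yn-1-ol | CC(C)C#CCO | starting material
10 | 4-methylpent-2-yn-1-yl methanesulfonate | CC(C)C#CCOS(C)(=O)=O | intermediate
11 | bromo(2-{(1S,2S)-2-[3-(methoxymethoxy)prop-1-en-2-yl]-1-methylcyclopropyl}ethyl)magnesium | C=C(COCOC)[C@H]1C[C@@]1(C)CC[Mg]Br | intermediate
12 | (1R,2S)-2-[3-(methoxymethoxy)prop-1-en-2-yl]-1-methyl-1-[3-(propan-2-yl)penta-3,4-dien-1-yl]cyclopropane (alkenyl and allene arms cis) | C=C(COCOC)[C@H]1C[C@@]1(C)CCC(C(C)C)=C=C | intermediate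
13 | (8aR)-6-[(methoxymethoxy)methyl]-8a-methyl-3-(propan-2-yl)-1,2,4,5,8,8a-hexahydroazulene | COCOCC1=CC[C@@]2(C)CCC(C(C)C)=C2CC1 | intermediate
14 | [(8aR)-8a-methyl-3-(propan-2-yl)-1,2,4,5,8,8a-hexahydroazulen-6-yl]methanol | OCC1=CC[C@@]2(C)CCC(C(C)C)=C2CC1 | intermediate
15 | 4-hydroxy-3-methoxybenzoic acid (vanillic acid) | COc1cc(C(=O)O)ccc1O | starting material
16 | [(8aR)-8a-methyl-3-(propan-2-yl)-1,2,4,5,8,8a-hexahydroazulen-6-yl]methyl 4-hydroxy-3-methoxybenzoate | COc1cc(C(=O)OCC2=CC[C@@]3(C)CCC(C(C)C)=C3CC2)ccc1O | target

**Step count**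

Total steps: 11. Longest linear sequence: 10 (steps 1–6 and 8–11); step 7 is a one-step side branch.

**Steps most likely to fail**

1. Step 9. The rhodium may cleave the less hindered cyclopropane bond, or the tertiary alkylrhodium may undergo β-hydride elimination to dienes. The bis-allyl complex may close the five-membered [3+2] ring instead, and the allene may oligomerise on rhodium. The fallback uses known chemistry, sets out from bromide 8 and comes back at 13.
   - The Grignard reagent 11 made from 8 is added to acrolein (THF, −78 °C) to give 5-{(1R,2S)-2-[3-(methoxymethoxy)prop-1-en-2-yl]-1-methylcyclopropyl}pent-1-en-3-ol F1 (both carbinol epimers).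
   - Silylation (TBSCl, imidazole, DMF) gives its tert-butyldimethylsilyl ether F2.
   - F2 is a vinylcyclopropane with a plain terminal alkene tethered cis on the cyclopropane, the class for which the rhodium-catalysed [5+2] mode is established. With [Rh(CO)2Cl]2 in toluene at 90 °C it should give the octahydroazulene silyl ether F3.
   - TBAF then gives the octahydroazulen-3-ol F4, and Dess–Martin periodinane the hexahydroazulen-3(1H)-one F5.
   - i-PrMgCl with CeCl3 gives the tertiary alcohol F6, and dehydration with SOCl2 and pyridine toward the ring-fusion carbon gives 13.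

2. Step 8. Direct SN2 displacement at the propargylic CH2 may compete with SN2' attack at the hindered, isopropyl-bearing alkyne carbon, and Wurtz coupling may occur during Grignard formation. The fallback reverses the polarity, sets out from bromide 8 and comes back at 12.
   - 8 alkylates the dianion of propargyl alcohol (n-BuLi, 2 equiv, THF–DMPU, −78 °C to rt) to give 5-{(1R,2S)-2-[3-(methoxymethoxy)prop-1-en-2-yl]-1-methylcyclopropyl}pent-2-yn-1-ol F7.
   - MsCl and Et3N give its methanesulfonate F8.
   - i-PrMgCl with CuBr·SMe2 (THF, −78 °C) then attacks, in the SN2' sense, the alkyne carbon that carries the unbranched chain and gives 12.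

3. Step 3. Enantioface discrimination in the carbene addition to the 1,1-disubstituted alkene may be incomplete, and carbene dimerisation may compete. The fallback is a resolution, sets out from diazoacetate 3 and comes back at 4.
   - Rh2(OAc)4 in CH2Cl2 gives racemic cis-6-methyl-3-oxabicyclo[4.1.0]heptan-2-one F9.
   - AlMe3-mediated aminolysis with (S)-1-phenylethylamine gives two diastereomeric hydroxy amides, separated by chromatography or crystallisation: (1S,2S)-2-(2-hydroxyethyl)-2-methyl-N-[(1S)-1-phenylethyl]cyclopropane-1-carboxamide F10 and its (1R,2R) diastereomer F11, which is set aside.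
   - F10 is relactonised with aqueous H2SO4 in dioxane at 80 °C to 4.

**Further compounds**

F1 | step 9 | 5-{(1R,2S)-2-[3-(methoxymethoxy)prop-1-en-2-yl]-1-methylcyclopropyl}pent-1-en-3-ol (carbinol epimers) | C=C(COCOC)[C@H]1C[C@@]1(C)CCC(O)C=C
F2 | step 9 | tert-butyl[(5-{(1R,2S)-2-[3-(methoxymethoxy)prop-1-en-2-yl]-1-methylcyclopropyl}pent-1-en-3-yl)oxy]dimethylsilane | C=C(COCOC)[C@H]1C[C@@]1(C)CCC(O[Si](C)(C)C(C)(C)C)C=C
F3 | step 9 | tert-butyl({(8aR)-6-[(methoxymethoxy)methyl]-8a-methyl-1,2,3,3a,4,5,8,8a-octahydroazulen-3-yl}oxy)dimethylsilane (epimers at C3 and C3a) | COCOCC1=CC[C@@]2(C)CCC(O[Si](C)(C)C(C)(C)C)C2CC1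
F4 | step 9 | (8aR)-6-[(methoxymethoxy)methyl]-8a-methyl-1,2,3,3a,4,5,8,8a-octahydroazulen-3-ol | COCOCC1=CC[C@@]2(C)CCC(O)C2CC1
F5 | step 9 | (8aR)-6-[(methoxymethoxy)methyl]-8a-methyl-2,3a,4,5,8,8a-hexahydroazulen-3(1H)-one | COCOCC1=CC[C@@]2(C)CCC(=O)C2CC1
F6 | step 9 | (8aR)-6-[(methoxymethoxy)methyl]-8a-methyl-3-(propan-2-yl)-1,2,3,3a,4,5,8,8a-octahydroazulen-3-ol | COCOCC1=CC[C@@]2(C)CCC(O)(C(C)C)C2CC1
F7 | step 8 | 5-{(1R,2S)-2-[3-(methoxymethoxy)prop-1-en-2-yl]-1-methylcyclopropyl}pent-2-yn-1-ol | C=C(COCOC)[C@H]1C[C@@]1(C)CCC#CCO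
F8 | step 8 | 5-{(1R,2S)-2-[3-(methoxymethoxy)prop-1-en-2-yl]-1-methylcyclopropyl}pent-2-yn-1-yl methanesulfonate | C=C(COCOC)[C@H]1C[C@@]1(C)CCC#CCOS(C)(=O)=O
F9 | step 3 | racemic cis-6-methyl-3-oxabicyclo[4.1.0]heptan-2-one | O=C1OCCC2(C)CC12
F10 | step 3 | (1S,2S)-2-(2-hydroxyethyl)-2-methyl-N-[(1S)-1-phenylethyl]cyclopropane-1-carboxamide | C[C@H](NC(=O)[C@H]1C[C@@]1(C)CCO)c1ccccc1
F11 | step 3 | (1R,2R)-2-(2-hydroxyethyl)-2-methyl-N-[(1S)-1-phenylethyl]cyclopropane-1-carboxamide | C[C@H](NC(=O)[C@@H]1C[C@]1(C)CCO)c1ccccc1
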